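Count the ligand.

| setting | cedar | elm | birch | larch |
|---|---|---|---|---|
| starting complex | 10 mM (fed, over 32.0 s) | 10 mM | 10 mM | 10 mM |
| incoming ligand | 7.00 mM | 7.00 mM | 7.00 mM (fed, over 32.0 s) | 7.00 mM |
| leaving ligand | 10.0 mM | 10.0 mM | 10.0 mM | 10.0 mM |
| time | 40 s |  | 40 s | 40 s |
| remark | a stirred flask in which starting complex is dosed at a steady rate over 32.0 s without added volume, worked up at 40 s | a single well-mixed tank run continuously and read at steady state, 40 s in it on average | a stirred flask in which incoming ligand is dosed at a steady rate over 32.0 s without added volume, worked up at 40 s | a closed flask charged with all of it at once and left for 40 s |

    starting complex + incoming ligand ⇌ leaving ligand + complex with one exchanged (K1 = 0.49, k1 = 11.5 M⁻¹ s⁻¹)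
    complex with one exchanged + incoming ligand ⇌ leaving ligand + complex with two exchanged (K2 = 3.51, k2 = 6.75 M⁻¹ s⁻¹)
    complex with two exchanged + incoming ligand ⇌ leaving ligand + complex with three exchanged (K3 = 0.508, k3 = 14.0 M⁻¹ s⁻¹)
    complex with one exchanged → over-reaction product A (k4 = 3.01 × 10⁻⁵ s⁻¹)
    complex with one exchanged + incoming ligand → over-reaction product B (k5 = 0.202 M⁻¹ s⁻¹)

- the stated concentrations are those of everything mixed, before any reaction; amounts are the same in each set-up
- the feed brings no volume worth counting
- the share counts what is present at the end, not what went on to other products
- run time (cedar): 40 s

* the set-up with the highest share of complex with one exchanged in all that became complex with one exchanged or complex with two exchanged or complex with three exchanged or over-reaction product B, at the outlet or at the end ("none" if the first two lie within 2 percentage points) (cedar / elm / birch / larch / none)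
* share of complex with one exchanged in all that became complex with one exchanged or complex with two exchanged or complex with three exchanged or over-reaction product B, at the outlet or at the end, cedar
* share of complex with one exchanged in all that became complex with one exchanged or complex with two exchanged or complex with three exchanged or over-reaction product B, at the outlet or at the end, elm
* share of complex with one exchanged in all that became complex with one exchanged or complex with two exchanged or complex with three exchanged or over-reaction product B, at the outlet or at the end, birch
* share of complex with one exchanged in all that became complex with one exchanged or complex with two exchanged or complex with three exchanged or over-reaction product B, at the outlet or at the end, larch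

I keep the ledger on the incoming ligand, the limiting reagent by charge: it stands at 0.700 of the starting complex charged. The first entry is the first exchange. Its forward half-life in larch is 8.6 s, shorter than the 40 s of the run, but with the ligands as charged, equilibrium allows complex with one exchanged a ratio of 0.343 to starting complex, so part of the charge stays free. The second entry is the second exchange, which costs a further ligand and lowers the asked share. I carry its turnover count: the forward turnovers of step 2 open to a complex with one exchanged during its time in the vessel, with ligand at its full charge and the way back not counted. For larch this is 1.89. Complex with three exchanged books one more ligand on top of this entry. Over-reaction product B costs two ligands in total, and its selectivity factor against the second exchange is 0.0299; its half-life in larch, 8.2 min, is longer than the run. Over-reaction product A takes no ligand and leaves the larch share unchanged. What no entry holds stays free, and the books close.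

Now the vessels. Elm has the same count as larch, on average, but a tank spreads the stays, so the fraction not turned over is 0.346, against 0.151 in larch. In birch the ligand arrives over 32.0 s, which leaves a count of 1.13 and an unturned fraction of 0.322. In cedar the complex has the same mean stay, so its count is the same. These fractions are not shares, and I use them to rank the vessels. I commit to larch as the lowest and leave the top open, because 0.346 and 0.322 stand too near to rank.

The forecast gives 57% for cedar, 61% for elm, 62% for birch and 52% for larch, and its best is none: “Dosing the ligand and the continuous tank both hold back the second exchange about equally”.

The flask gives 59.5% for cedar, 60.5% for elm, 64.9% for birch and 52.7% for larch, so the best is birch, 4.4 percentage points ahead of elm, where the forecast had 1 point. At 40.0 s birch still holds 60.7% of its ligand charge free. Birch and cedar carry the same count, 1.13, yet stand 5.4 points apart. A neighbour of birch, dosed the same way with 18 mM of ligand, has a count of 2.92, and its share is 38.9%.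

(The numbers were chosen freely; what happens was integrated by code.)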